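A direct plan would take both benzene rings from the shelf and join them at the end.
1,3-Dimethoxy-5-pentylbenzene A1 would be brominated and carboxylated through its aryllithium to 2,4-dimethoxy-6-pentylbenzoic acid A2.
Lateral lithiation and ethylation of tert-butyl 2-methoxy-6-methylbenzoate A3 would give tert-butyl 2-methoxy-6-propylbenzoate A4, and C–H borylation of A4 would give boronic acid A5.
A2 and A5 would be joined by a Cu(OTf)2-mediated Chan–Lam O-arylation to depside tert-butyl ester A6, and acidolysis of A6 would free the acid.
Weak point 1, the O-arylation of A2 with A5: a di-ortho-substituted carboxylate and an electron-poor boronic acid, prone to protodeboronation and needed in excess although it is a multi-step fragment, would carry the only convergent step.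
Weak point 2, the borylation of A4 and the cleavage of its boronate: two operations that build no skeleton, only to mark the carbon that will bear the ester oxygen.
Weak point 3, the halogen–lithium exchange on A1 and the lateral lithiation of A3: long arene decoration, with self-condensation risk, to reach two simple orsellinate-type acids.

**Retrosynthetic overview**
Ring A is an orsellinate-type tetraketide (carboxyl carbon on C1, oxygen on C2 and C4, pentyl on C6); it is cut back to an aryl 3,5,7-triketo ester, and this to the para-hydroxyl of ring B plus an acylketene masked as a diketo-dioxinone.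
Key disconnection: the depside C(=O)–O bond and the C1–C6 bond of ring A form in one operation; the phenol captures the ketene and the new triketo ester folds by aldol condensation into ring A.
Ring B is closed first, from acyclic material: dibenzyl malonate and (E)-hept-3-en-2-one give a cyclohexane-1,3-dione ester by Michael addition and Claisen closure, and aromatisation gives benzyl 2,4-dihydroxy-6-propylbenzoate, so the oxygen on C4 of ring B comes with the building block.
The ester is made while its carbonyl carbon is still a ketene, so no hindered acid is esterified and no boron or copper chemistry is needed.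
One global methylation sets all three methoxy groups, because the only oxygen that must stay free of methyl is by then the ester oxygen; hydrogenolysis of the benzyl ester ends the route.

Key step: step 5

Assumption: N-methoxy-N-methylhexanamide is bought (otherwise one step from hexanoyl chloride and N,O-dimethylhydroxylamine hydrochloride); 1,3-dicarbonyl compounds are drawn as keto tautomers, and compounds 9, 10 and 11 are racemic, their stereocentres vanishing on aromatisation.

Step 1
Reactants: 1 2,2,6-trimethyl-4H-1,3-dioxin-4-one
Product: 3 2,2-dimethyl-6-(2-oxopropyl)-4H-1,3-dioxin-4-one, via lithium dienolate 2 (not isolated)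
Conditions: LiN(SiMe3)2 (1.0 equiv), THF, −78 °C; AcCl (0.5 equiv), −78 to −20 °C; aq HCl
Reagents that add atoms: acetyl chloride, CC(=O)Cl
Why: Vinylogous Claisen-type C-acylation: deprotonation of the 6-methyl group gives the extended dienolate, which is acylated at its terminal carbon; the second equivalent of dienolate takes up the acidic proton of the product, and the 1 so regenerated is recovered.

Step 2
Reactants: 3 2,2-dimethyl-6-(2-oxopropyl)-4H-1,3-dioxin-4-one; 4 N-methoxy-N-methylhexanamide
Product: 6 6-(2,4-dioxononyl)-2,2-dimethyl-4H-1,3-dioxin-4-one, via dilithium dianion 5 (not isolated)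
Conditions: LiN(iPr)2 (2.1 equiv), THF, −78 °C; 4 (0.8 equiv), −78 to −40 °C; aq HCl to pH 3
Reagents that add atoms: none
Why: Claisen-type acylation of a 1,3-dicarbonyl dianion: the terminal carbanion, formed last, is the most nucleophilic site, and the chelated tetrahedral adduct of the N-methoxy-N-methylamide survives until work-up, so the new diketone is not attacked again.

Step 3
Reactants: 7 dibenzyl propanedioate (dibenzyl malonate); 8 (E)-hept-3-en-2-one
Product: 10 benzyl 2,4-dioxo-6-propylcyclohexane-1-carboxylate, via Michael adduct 9 (not isolated)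
Conditions: NaH (1.1 equiv), THF, 0 °C; 8 (1.0 equiv), rt then 65 °C; aq HCl
Reagents that add atoms: none
Why: Michael addition of the sodium salt of 7 to the enone, then an intramolecular Claisen (Dieckmann-type) condensation of the methyl ketone enolate onto one benzyl ester, closes the six-membered ring and is driven by deprotonation of the acidic 1,3-dione as it forms; the two stereocentres (C1 and C6) form without control as a racemic mixture and disappear in step 4.

Step 4
Reactants: 10 benzyl 2,4-dioxo-6-propylcyclohexane-1-carboxylate
Product: 12 benzyl 2,4-dihydroxy-6-propylbenzoate, via bromo dione 11 (not isolated)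
Conditions: Br2 (1.0 equiv), DMF, 0 °C, 1 h; then 80 °C
Reagents that add atoms: none
Why: Oxidative aromatisation by bromination and dehydrobromination, the classical entry from 2,4-dioxocyclohexanecarboxylates to 6-alkyl-2,4-dihydroxybenzoates: the enolised 1,3-dione is brominated at C3, and on warming hydrogen bromide is lost (after acid-promoted migration of bromine to a neighbouring α-carbon) and the cyclohexenedione enolises to the arene, with DMF buffering the acid.

Step 5
Reactants: 6 6-(2,4-dioxononyl)-2,2-dimethyl-4H-1,3-dioxin-4-one; 12 benzyl 2,4-dihydroxy-6-propylbenzoate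
Product: 15 benzyl 4-[(2,4-dihydroxy-6-pentylbenzoyl)oxy]-2-hydroxy-6-propylbenzoate, via acylketene 13 (not isolated), via aryl triketo ester 14 (not isolated)
Conditions: 12 (2 equiv, excess recovered), PhMe, 110 °C, slow addition of 6; then Et3N, CH2Cl2, 0 °C to rt; then HCl (4 M in dioxane), rt
Reagents that add atoms: none
Why: Proposed new method: heating 6 triggers a retro-[4+2] loss of acetone to acylketene 13, which the free para-hydroxyl of 12 should capture by concerted O–H addition to give aryl 3,5,7-triketo ester 14; Et3N then enolises 14 at C2 (between ester and ketone), and this carbon attacks the C7 ketone in a 6-exo-trig aldol closure that, after acid-promoted loss of water and tautomerisation, leaves ring A as a 2,4-dihydroxy-6-pentylbenzoate already esterified to ring B. The closest known reaction type is the one-pot capture of diketo-dioxinone-derived acylketenes by alcohols followed by aldol aromatisation to resorcylate esters, together with the acetoacetylation of phenols by 2,2,6-trimethyl-4H-1,3-dioxin-4-one; what has not been shown is the fold of a triketo ester whose alkoxy part is a phenol. No stereocenter is formed. Three selectivities are needed: between the two hydroxyls of 12, where the ortho-hydroxyl is tied up in a hydrogen bond to the benzyl ester and flanked by it, as in the para-selective acylation of 2,4-dihydroxybenzoates; between capture of 13 by 12 and by its own enol (pyranone formation), which excess 12 and slow addition of 6 should decide; and between the C2-to-C7 aldol and attack on the aryl ester carbon (C6-to-C1 Claisen or O5-to-C1 lactonisation, both expelling 12), which a weak amine base at low temperature should decide because only a monoenolate forms and the ketone is then the more electrophilic carbonyl. The step replaces the esterification of a di-ortho-substituted benzoic acid, because the ester carbon is acylated while it is still a ketene.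

Step 6
Reactants: 15 benzyl 4-[(2,4-dihydroxy-6-pentylbenzoyl)oxy]-2-hydroxy-6-propylbenzoate
Product: 16 benzyl 4-[(2,4-dimethoxy-6-pentylbenzoyl)oxy]-2-methoxy-6-propylbenzoate
Conditions: MeI (6 equiv), K2CO3 (4.5 equiv), acetone, 56 °C
Reagents that add atoms: iodomethane, CI
Why: Williamson ether synthesis on all three phenols at once; no differentiation is needed because the fourth phenolic oxygen is the ester oxygen, and anhydrous K2CO3 in acetone offers no nucleophile to the depside carbonyl, which is shielded by two ortho substituents.

Step 7
Reactants: 16 benzyl 4-[(2,4-dimethoxy-6-pentylbenzoyl)oxy]-2-methoxy-6-propylbenzoate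
Product: 17 4-[(2,4-dimethoxy-6-pentylbenzoyl)oxy]-2-methoxy-6-propylbenzoic acid
Conditions: H2 (1 atm), Pd/C (10 wt%), EtOAc, rt; filter, evaporate, recrystallise
Reagents that add atoms: none
Why: Catalytic hydrogenolysis of the benzylic C–O bond frees the acid under neutral conditions; the aryl ester, the methyl ethers and the alkyl chains are inert, and the hindered carbonyl never has to be attacked.

**Compound list**
1 | 2,2,6-trimethyl-4H-1,3-dioxin-4-one | CC1=CC(=O)OC(C)(C)O1 | starting material
2 | lithium 2,2-dimethyl-6-methylidene-6H-1,3-dioxin-4-olate (dienolate of 1) | [Li]OC1=CC(=C)OC(C)(C)O1 | intermediate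
3 | 2,2-dimethyl-6-(2-oxopropyl)-4H-1,3-dioxin-4-one | CC(=O)CC1=CC(=O)OC(C)(C)O1 | intermediate
4 | N-methoxy-N-methylhexanamide | CCCCCC(=O)N(C)OC | starting material
5 | dilithium dianion of 3 (terminal enolate and ring dienolate) | C=C(O[Li])C=C1C=C(O[Li])OC(C)(C)O1 | intermediate
6 | 6-(2,4-dioxononyl)-2,2-dimethyl-4H-1,3-dioxin-4-one | CCCCCC(=O)CC(=O)CC1=CC(=O)OC(C)(C)O1 | intermediate
7 | dibenzyl propanedioate (dibenzyl malonate) | O=C(CC(=O)OCc1ccccc1)OCc1ccccc1 | starting material
8 | (E)-hept-3-en-2-one | CCC/C=C/C(C)=O | starting material
9 | dibenzyl 2-(2-oxoheptan-4-yl)propanedioate (Michael adduct, racemic, present as its sodium enolate) | CCCC(CC(C)=O)C(C(=O)OCc1ccccc1)C(=O)OCc1ccccc1 | intermediate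
10 | benzyl 2,4-dioxo-6-propylcyclohexane-1-carboxylate (racemic, C1/C6 configuration not controlled, largely enolised) | CCCC1CC(=O)CC(=O)C1C(=O)OCc1ccccc1 | intermediate
11 | benzyl 3-bromo-2,4-dioxo-6-propylcyclohexane-1-carboxylate (racemic, first-formed bromo dione) | CCCC1CC(=O)C(Br)C(=O)C1C(=O)OCc1ccccc1 | intermediate
12 | benzyl 2,4-dihydroxy-6-propylbenzoate | CCCc1cc(O)cc(O)c1C(=O)OCc1ccccc1 | intermediate
13 | dodec-1-ene-1,3,5,7-tetrone (acylketene) | CCCCCC(=O)CC(=O)CC(=O)C=C=O | intermediate
14 | benzyl 2-hydroxy-6-propyl-4-[(3,5,7-trioxododecanoyl)oxy]benzoate | CCCCCC(=O)CC(=O)CC(=O)CC(=O)Oc1cc(O)c(C(=O)OCc2ccccc2)c(CCC)c1 | intermediate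
15 | benzyl 4-[(2,4-dihydroxy-6-pentylbenzoyl)oxy]-2-hydroxy-6-propylbenzoate | CCCCCc1cc(O)cc(O)c1C(=O)Oc1cc(O)c(C(=O)OCc2ccccc2)c(CCC)c1 | intermediate
16 | benzyl 4-[(2,4-dimethoxy-6-pentylbenzoyl)oxy]-2-methoxy-6-propylbenzoate | CCCCCc1cc(OC)cc(OC)c1C(=O)Oc1cc(CCC)c(C(=O)OCc2ccccc2)c(OC)c1 | intermediate
17 | 4-[(2,4-dimethoxy-6-pentylbenzoyl)oxy]-2-methoxy-6-propylbenzoic acid | CCCCCc1cc(OC)cc(OC)c1C(=O)Oc1cc(CCC)c(C(=O)O)c(OC)c1 | target

**Step count and risks**
Total steps: 7. Longest linear sequence: 5 (steps 1, 2, 5, 6, 7, or steps 3, 4, 5, 6, 7).

Step 5. The ketene may close onto its own enol faster than the phenol captures it, and the aryl triketo ester may cyclise at the ester carbon and expel the phenol in place of the aldol fold. The fallback keeps the idea of building ring A on an ester that is formed while unhindered, but closes the ring by cycloaddition. It sets out from 12, which would be esterified at its para-hydroxyl with oct-2-ynoic acid (Steglich esterification: DCC, cat. DMAP, CH2Cl2, 0 °C) to benzyl 2-hydroxy-4-(oct-2-ynoyloxy)-6-propylbenzoate F1. A Diels–Alder reaction of F1 with 1,1-dimethoxy-3-(trimethylsilyloxy)buta-1,3-diene (PhMe, 110 °C), loss of methanol from the adduct and desilylation on acidic work-up would give benzyl 2-hydroxy-4-[(4-hydroxy-2-methoxy-6-pentylbenzoyl)oxy]-6-propylbenzoate F2, with the ortho-methoxy group of ring A set by the regiochemistry of the cycloaddition. Methylation of its two remaining hydroxyls under the conditions of step 6 comes back to the route at 16.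

Step 2. Proton transfer from the amide or the product to the dianion, and O-acylation, may stall the chain extension. The fallback builds the second ketone by C-acylation of a β-keto ester in place of a dianion. It sets out from 1, whose dienolate 2 would be acylated with allyl 3-chloro-3-oxopropanoate to allyl 4-(2,2-dimethyl-4-oxo-4H-1,3-dioxin-6-yl)-3-oxobutanoate F3. C-acylation of F3 with hexanoyl chloride (MgCl2, pyridine, CH2Cl2) would give allyl 2-[(2,2-dimethyl-4-oxo-4H-1,3-dioxin-6-yl)acetyl]-3-oxooctanoate F4. Pd(PPh3)4 (zerovalent palladium) with morpholine in THF would then remove the allyl group and the carboxyl carbon and come back to the route at 6.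

Step 4. Bromine may also substitute the electron-rich ring once the arene has formed, and the hydrogen bromide set free may cleave the benzyl ester. The fallback folds ring B from an open poly-β-carbonyl chain in place of oxidising a carbocycle. It sets out from 3, whose dianion 5 would be acylated with N-methoxy-N-methylbutanamide to 6-(2,4-dioxoheptyl)-2,2-dimethyl-4H-1,3-dioxin-4-one F5. Heating F5 with benzyl alcohol in toluene at 110 °C would release acetone and give, by capture of the ketene, benzyl 3,5,7-trioxodecanoate F6. K2CO3 in iPrOH/CH2Cl2 and then HCl in MeOH would fold F6 by aldol condensation and dehydration and come back to the route at 12.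

**Further compounds**
F1 | step 5 | benzyl 2-hydroxy-4-(oct-2-ynoyloxy)-6-propylbenzoate | CCCCCC#CC(=O)Oc1cc(O)c(C(=O)OCc2ccccc2)c(CCC)c1
F2 | step 5 | benzyl 2-hydroxy-4-[(4-hydroxy-2-methoxy-6-pentylbenzoyl)oxy]-6-propylbenzoate | CCCCCc1cc(O)cc(OC)c1C(=O)Oc1cc(O)c(C(=O)OCc2ccccc2)c(CCC)c1
F3 | step 2 | allyl 4-(2,2-dimethyl-4-oxo-4H-1,3-dioxin-6-yl)-3-oxobutanoate | C=CCOC(=O)CC(=O)CC1=CC(=O)OC(C)(C)O1
F4 | step 2 | allyl 2-[(2,2-dimethyl-4-oxo-4H-1,3-dioxin-6-yl)acetyl]-3-oxooctanoate (racemic, enolisable) | CCCCCC(=O)C(C(=O)OCC=C)C(=O)CC1=CC(=O)OC(C)(C)O1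
F5 | step 4 | 6-(2,4-dioxoheptyl)-2,2-dimethyl-4H-1,3-dioxin-4-one | CCCC(=O)CC(=O)CC1=CC(=O)OC(C)(C)O1
F6 | step 4 | benzyl 3,5,7-trioxodecanoate | CCCC(=O)CC(=O)CC(=O)CC(=O)OCc1ccccc1
A1 | direct plan | 1,3-dimethoxy-5-pentylbenzene | CCCCCc1cc(OC)cc(OC)c1
A2 | direct plan | 2,4-dimethoxy-6-pentylbenzoic acid | CCCCCc1cc(OC)cc(OC)c1C(=O)O
A3 | direct plan | tert-butyl 2-methoxy-6-methylbenzoate | COc1cccc(C)c1C(=O)OC(C)(C)C
A4 | direct plan | tert-butyl 2-methoxy-6-propylbenzoate | CCCc1cccc(OC)c1C(=O)OC(C)(C)C
A5 | direct plan | [4-(tert-butoxycarbonyl)-3-methoxy-5-propylphenyl]boronic acid | CCCc1cc(B(O)O)cc(OC)c1C(=O)OC(C)(C)C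
A6 | direct plan | tert-butyl 4-[(2,4-dimethoxy-6-pentylbenzoyl)oxy]-2-methoxy-6-propylbenzoate | CCCCCc1cc(OC)cc(OC)c1C(=O)Oc1cc(CCC)c(C(=O)OC(C)(C)C)c(OC)c1
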